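**Retrosynthetic overview**

1. Last bond made: the tertiary C–Cl, by chloride opening (net retention, through the bromonium ion) of a temporary oxygen bridge between the ring carbinol carbon and the chlorine-bearing carbon (a 2-bromo-7-oxabicyclo[2.2.1]heptane).
2. Key operation: ring-closing metathesis joins the future CHBr and C(CH3)Cl carbons as the C=C of a 4-methylcyclohex-3-en-1-ol, and NBS closes the oxygen bridge in the same flask. The diene comes from a Weinreb amide and two Grignard reagents (3-methylbut-3-enyl, then allyl) at the future carbinol carbon.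
3. Enabling feature: in the six-membered ring the vicinal, trans CHBr–C(CH3)Cl pair is the retron of a ring alkene, and the carbinol carbon of that ring lies 1,3 to CHBr and 1,4 to C(CH3)Cl with its OH cis to Cl and trans to Br, so its oxygen can reach across the ring and fix both halogen-bearing stereocenters.
4. Cyclopentane: mapped onto (1R,3S)-camphoric acid. The quaternary C–CH3, the gem-dimethyl carbon and the other three ring carbons are kept; the C1 carboxyl carbon becomes the cyclohexane carbinol carbon; the C3 carboxyl is excised to an alkene, then an enone, from which the CHOH and CHBr carbons are made.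
5. Ring order: cyclopentane (chiral pool) → cyclohexene (metathesis) → temporary oxolane bridge → bridge opened by chloride.

Key step: step 13

Remark: in step 6 the antipode of the bisphosphine is the one that places boron on the enone face anti to the carboxamide, to be fixed by a trial run with each antipode; all later stereocenters follow from the substrate.

**Route**

Step 1
Reactants: 1 (1R,3S)-camphoric acid
Product: 2 (1R,3S)-3-(methoxycarbonyl)-1,2,2-trimethylcyclopentane-1-carboxylic acid
Conditions: MeOH, H2SO4 (cat.), 65 °C
Reagents that add atoms: methanol, CO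
Why: Fischer esterification should stop at the secondary carboxyl, because the carboxyl on the quaternary carbon is flanked by two fully substituted carbons and reacts far more slowly; no stereocenter is touched.

Step 2
Reactants: 2 (1R,3S)-3-(methoxycarbonyl)-1,2,2-trimethylcyclopentane-1-carboxylic acid
Product: 4 methyl (1S,3R)-3-[methoxy(methyl)carbamoyl]-2,2,3-trimethylcyclopentane-1-carboxylate, via acid chloride 3 (not isolated)
Conditions: (COCl)2, DMF (cat.), CH2Cl2, 0 to 25 °C; then MeNH(OMe)·HCl, pyridine, DMAP (cat.), 25 °C
Reagents that add atoms: N,O-dimethylhydroxylamine hydrochloride, CNOC.Cl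
Why: Acid chloride formation followed by amidation (Weinreb amide synthesis) turns the hindered tertiary carboxyl into an acyl donor that later accepts exactly one organometallic; the quaternary stereocenter cannot epimerise.

Step 3
Reactants: 4 methyl (1S,3R)-3-[methoxy(methyl)carbamoyl]-2,2,3-trimethylcyclopentane-1-carboxylate
Product: 5 (1S,3R)-3-[methoxy(methyl)carbamoyl]-2,2,3-trimethylcyclopentane-1-carboxylic acid
Conditions: LiOH·H2O, THF/MeOH/H2O, 50 °C; then 1 M HCl
Reagents that add atoms: lithium hydroxide, [Li+].[OH-]
Why: Saponification (BAc2) cleaves the secondary methyl ester while the neopentyl-type Weinreb amide is too hindered to hydrolyse; epimerisation next to the new carboxyl would be harmless because that carbon becomes sp2 in step 4.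

Step 4
Reactants: 5 (1S,3R)-3-[methoxy(methyl)carbamoyl]-2,2,3-trimethylcyclopentane-1-carboxylic acid
Product: 6 (1R)-N-methoxy-N,1,2,2-tetramethylcyclopent-3-ene-1-carboxamide
Conditions: Pb(OAc)4, Cu(OAc)2 (0.2 equiv), pyridine, benzene, 80 °C
Reagents that add atoms: none
Why: Kochi oxidative decarboxylation: the secondary radical left after loss of CO2 is oxidised by divalent copper with loss of a β-hydrogen, and only the ring CH2 neighbour carries one, so a single cyclopentene is expected.

Step 5
Reactants: 6 (1R)-N-methoxy-N,1,2,2-tetramethylcyclopent-3-ene-1-carboxamide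
Product: 8 (1S)-N-methoxy-N,1,5,5-tetramethyl-2-oxocyclopent-3-ene-1-carboxamide, via allylic alcohol 7 (not isolated)
Conditions: SeO2, 1,4-dioxane, 90 °C; then Dess–Martin periodinane, CH2Cl2, 25 °C
Reagents that add atoms: selenium dioxide, O=[Se]=O
Why: Riley oxidation (ene reaction of SeO2, then [2,3]-sigmatropic shift) hydroxylates the only allylic CH2 without net migration of the double bond, and Dess–Martin oxidation of the crude epimeric allylic alcohols converges on one enone, so the carbinol configuration is irrelevant.

Step 6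
Reactants: 8 (1S)-N-methoxy-N,1,5,5-tetramethyl-2-oxocyclopent-3-ene-1-carboxamide
Product: 10 (1S,3R)-3-hydroxy-N-methoxy-N,1,2,2-tetramethyl-5-oxocyclopentane-1-carboxamide, via boronate 9 (not isolated)
Conditions: CuCl (5 mol %), NaOt-Bu (10 mol %), (R,R)- or (S,S)-2,3-bis(tert-butylmethylphosphino)quinoxaline (6 mol %, antipode as in the remark), B2pin2, MeOH, THF, 25 °C; then 30% H2O2, aq. NaHCO3, 0 °C
Reagents that add atoms: hydrogen peroxide, OO
Why: Copper-catalysed conjugate borylation of a cyclic enone, with the face of the β-carbon chosen by the chiral bisphosphine (boron anti to the carboxamide, the remote quaternary centre exerting little bias), followed by stereoretentive oxidation of the C–B bond, sets the (R) carbinol carbon that is inverted in step 11.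

Step 7
Reactants: 10 (1S,3R)-3-hydroxy-N-methoxy-N,1,2,2-tetramethyl-5-oxocyclopentane-1-carboxamide
Product: 11 (1S,3R,5R)-3,5-dihydroxy-N-methoxy-N,1,2,2-tetramethylcyclopentane-1-carboxamide
Conditions: Me4NBH(OAc)3, MeCN/AcOH (1:1), −30 °C
Reagents that add atoms: none
Why: Evans–Saksena reduction: the hydroxyl binds boron and delivers hydride to its own face of the ketone, giving the anti 1,3-diol, that is the new carbinol cis to the carboxamide, which is also the outcome of approach from the methyl-bearing face.

Step 8
Reactants: 11 (1S,3R,5R)-3,5-dihydroxy-N-methoxy-N,1,2,2-tetramethylcyclopentane-1-carboxamide; 12 4-bromo-2-methylbut-1-ene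
Product: 14 1-[(1S,3R,5R)-3,5-dihydroxy-1,2,2-trimethylcyclopentyl]-4-methylpent-4-en-1-one, via Grignard reagent 13 (not isolated)
Conditions: 12, Mg, THF, 45 °C; then 11 (0.28 equiv relative to 13), 0 to 25 °C; aq. NH4Cl
Reagents that add atoms: none
Why: Weinreb ketone synthesis: after the two hydroxyls have consumed two equivalents of 13, the magnesium-chelated tetrahedral adduct survives until work-up and then releases the ketone, so no tertiary alcohol forms and no stereocenter is affected.

Step 9
Reactants: 14 1-[(1S,3R,5R)-3,5-dihydroxy-1,2,2-trimethylcyclopentyl]-4-methylpent-4-en-1-one; 15 allylmagnesium bromide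
Product: 16 (1R,3R,4S)-4-[(4R)-4-hydroxy-7-methylocta-1,7-dien-4-yl]-4,5,5-trimethylcyclopentane-1,3-diol
Conditions: 15 (4 equiv), Et2O/CH2Cl2, −78 °C; aq. NH4Cl
Reagents that add atoms: none
Why: Chelation-controlled (Cram chelate) Grignard addition: the magnesium alkoxide of the neighbouring ring hydroxyl holds the ketone oxygen syn to it and the allyl group should enter from the face flanked by the methyl group rather than by the gem-dimethyl ring carbon, which gives the (R) tertiary carbinol; the Felkin–Anh model with the gem-dimethyl carbon as the large group predicts the same face.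

Step 10
Reactants: 16 (1R,3R,4S)-4-[(4R)-4-hydroxy-7-methylocta-1,7-dien-4-yl]-4,5,5-trimethylcyclopentane-1,3-diol
Product: 17 (4R,4aS,6R,7aR)-2,2,4a,5,5-pentamethyl-4-(3-methylbut-3-en-1-yl)-4-(prop-2-en-1-yl)hexahydrocyclopenta[d][1,3]dioxin-6-ol
Conditions: 2,2-dimethoxypropane, PPTS (cat.), CH2Cl2, 25 °C
Reagents that add atoms: 2,2-dimethoxypropane, COC(C)(C)OC
Why: Acetalisation: only the cis-disposed secondary ring hydroxyl and the tertiary carbinol can close a 1,3-dioxane, whereas the trans hydroxyl next to the gem-dimethyl carbon cannot bridge and stays free.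

Step 11
Reactants: 17 (4R,4aS,6R,7aR)-2,2,4a,5,5-pentamethyl-4-(3-methylbut-3-en-1-yl)-4-(prop-2-en-1-yl)hexahydrocyclopenta[d][1,3]dioxin-6-ol
Product: 18 (4R,4aS,6S,7aR)-6-bromo-2,2,4a,5,5-pentamethyl-4-(3-methylbut-3-en-1-yl)-4-(prop-2-en-1-yl)hexahydrocyclopenta[d][1,3]dioxine
Conditions: PPh3, CBr4, 2,6-lutidine, toluene, 0 to 60 °C
Reagents that add atoms: carbon tetrabromide, BrC(Br)(Br)Br
Why: Appel reaction: bromide displaces the oxyphosphonium group by SN2 with inversion, a displacement with precedent in the cyclopentanols of steroid five-membered rings that carry the same quaternary neighbour, which places bromine cis to the two oxygen-bearing substituents.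

Step 12
Reactants: 18 (4R,4aS,6S,7aR)-6-bromo-2,2,4a,5,5-pentamethyl-4-(3-methylbut-3-en-1-yl)-4-(prop-2-en-1-yl)hexahydrocyclopenta[d][1,3]dioxine
Product: 19 (1R,2S,4S)-4-bromo-2-[(4R)-4-hydroxy-7-methylocta-1,7-dien-4-yl]-2,3,3-trimethylcyclopentan-1-ol
Conditions: PPTS (cat.), MeOH, 40 °C
Reagents that add atoms: none
Why: Acid-catalysed transacetalisation to methanol releases the 1,3-diol under conditions too mild to protonate the 1,1-disubstituted alkene or disturb the secondary bromide.

Step 13
Reactants: 19 (1R,2S,4S)-4-bromo-2-[(4R)-4-hydroxy-7-methylocta-1,7-dien-4-yl]-2,3,3-trimethylcyclopentan-1-ol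
Product: 21 (1R,2S,4S)-4-bromo-2-[(1R,3S,4S)-3-bromo-4-methyl-7-oxabicyclo[2.2.1]heptan-1-yl]-2,3,3-trimethylcyclopentan-1-ol, via cyclohexenol 20 (not isolated)
Conditions: second-generation Grubbs catalyst (H2IMes)(PCy3)Cl2Ru=CHPh (5 mol %), CH2Cl2 (0.005 M), 40 °C; then 0 °C, NBS (1.1 equiv), dark
Reagents that add atoms: N-bromosuccinimide, O=C1CCC(=O)N1Br
Why: The ruthenium benzylidene loads onto the allyl terminus and the resulting alkylidene closes the six-membered ring onto the 1,1-disubstituted alkene by [2+2] cycloaddition and cycloreversion with loss of ethylene, so that the future CHBr and C(CH3)Cl carbons become the trisubstituted ring C=C; NBS then forms bromonium ions reversibly on both faces and the tertiary hydroxyl captures the one on the opposite face at the methyl-bearing carbon. The closest known reaction types are ring-closing metathesis of 1,7-dienes to 1-methylcyclohexenes and the halo-etherification of 4-hydroxy-1-methylcyclohexenes (terpinen-4-ol type) to 2-halo-7-oxabicyclo[2.2.1]heptanes. The carbocycle closes by metathesis (six-membered, helped by the fully substituted carbinol carbon), the oxolane by a 5-exo, Markovnikov attack of oxygen across the ring through a boat conformer. The two new stereocenters are fixed by the carbinol carbon set in step 9: its oxygen can only reach the methyl-bearing carbon on its own face, and anti addition puts bromine on the other face (endo, trans to the bridge). The step needs face selection, which is secured because the bromonium ion syn to the hydroxyl has no internal nucleophile behind it and reverts, and regioselection, which is secured because the competing secondary hydroxyl on the cyclopentane would have to attack the secondary carbon or close a seven-membered ring.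

Step 14
Reactants: 21 (1R,2S,4S)-4-bromo-2-[(1R,3S,4S)-3-bromo-4-methyl-7-oxabicyclo[2.2.1]heptan-1-yl]-2,3,3-trimethylcyclopentan-1-ol
Product: 22 (1R,3S,4S)-3-bromo-1-[(1S,3S,5R)-3-bromo-5-hydroxy-1,2,2-trimethylcyclopentyl]-4-chloro-4-methylcyclohexan-1-ol
Conditions: TiCl4 (2.2 equiv), CH2Cl2, −78 to −40 °C; then pH 7 phosphate buffer
Reagents that add atoms: titanium tetrachloride, Cl[Ti](Cl)(Cl)Cl
Why: Lewis-acid chlorinolysis of a bridged tertiary ether, the reaction type known from the hydrogen halide cleavage of cineoles: titanium bound to the ring hydroxyl and the bridge oxygen should ionise the C–O bond at the methyl-bearing carbon with anti-periplanar participation of the endo bromine, and chloride should open the bromonium ion at the tertiary carbon on the face the oxygen has left (double inversion, net retention), so that chlorine ends cis to the tertiary hydroxyl and trans to bromine.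

**Compound list**

1 | (1R,3S)-camphoric acid, (1R,3S)-1,2,2-trimethylcyclopentane-1,3-dicarboxylic acid | CC1(C)[C@@H](C(=O)O)CC[C@@]1(C)C(=O)O | starting material
2 | (1R,3S)-3-(methoxycarbonyl)-1,2,2-trimethylcyclopentane-1-carboxylic acid | CC1(C)[C@@H](C(=O)OC)CC[C@@]1(C)C(=O)O | intermediate
3 | methyl (1S,3R)-3-(chlorocarbonyl)-2,2,3-trimethylcyclopentane-1-carboxylate | CC1(C)[C@@H](C(=O)OC)CC[C@@]1(C)C(Cl)=O | intermediate
4 | methyl (1S,3R)-3-[methoxy(methyl)carbamoyl]-2,2,3-trimethylcyclopentane-1-carboxylate | CC1(C)[C@@H](C(=O)OC)CC[C@@]1(C)C(=O)N(C)OC | intermediate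
5 | (1S,3R)-3-[methoxy(methyl)carbamoyl]-2,2,3-trimethylcyclopentane-1-carboxylic acid | CC1(C)[C@@H](C(=O)O)CC[C@@]1(C)C(=O)N(C)OC | intermediate
6 | (1R)-N-methoxy-N,1,2,2-tetramethylcyclopent-3-ene-1-carboxamide | CC1(C)C=CC[C@@]1(C)C(=O)N(C)OC | intermediate
7 | (1S)-5-hydroxy-N-methoxy-N,1,2,2-tetramethylcyclopent-3-ene-1-carboxamide (both carbinol epimers) | CC1(C)C=CC(O)[C@@]1(C)C(=O)N(C)OC | intermediate
8 | (1S)-N-methoxy-N,1,5,5-tetramethyl-2-oxocyclopent-3-ene-1-carboxamide | CC1(C)C=CC(=O)[C@@]1(C)C(=O)N(C)OC | intermediate
9 | (1S,3R)-N-methoxy-N,1,2,2-tetramethyl-5-oxo-3-(4,4,5,5-tetramethyl-1,3,2-dioxaborolan-2-yl)cyclopentane-1-carboxamide | CC1(C)[C@H](B2OC(C)(C)C(C)(C)O2)CC(=O)[C@@]1(C)C(=O)N(C)OC | intermediate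
10 | (1S,3R)-3-hydroxy-N-methoxy-N,1,2,2-tetramethyl-5-oxocyclopentane-1-carboxamide | CC1(C)[C@H](O)CC(=O)[C@@]1(C)C(=O)N(C)OC | intermediate
11 | (1S,3R,5R)-3,5-dihydroxy-N-methoxy-N,1,2,2-tetramethylcyclopentane-1-carboxamide | CC1(C)[C@H](O)C[C@@H](O)[C@@]1(C)C(=O)N(C)OC | intermediate
12 | 4-bromo-2-methylbut-1-ene | C=C(C)CCBr | starting material
13 | (3-methylbut-3-en-1-yl)magnesium bromide | C=C(C)CC[Mg]Br | intermediate
14 | 1-[(1S,3R,5R)-3,5-dihydroxy-1,2,2-trimethylcyclopentyl]-4-methylpent-4-en-1-one | CC1(C)[C@H](O)C[C@@H](O)[C@@]1(C)C(=O)CCC(C)=C | intermediate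
15 | allylmagnesium bromide (prop-2-en-1-ylmagnesium bromide, ether solution) | C=CC[Mg]Br | starting material
16 | (1R,3R,4S)-4-[(4R)-4-hydroxy-7-methylocta-1,7-dien-4-yl]-4,5,5-trimethylcyclopentane-1,3-diol | CC1(C)[C@H](O)C[C@@H](O)[C@@]1(C)[C@](O)(CC=C)CCC(C)=C | intermediate
17 | (4R,4aS,6R,7aR)-2,2,4a,5,5-pentamethyl-4-(3-methylbut-3-en-1-yl)-4-(prop-2-en-1-yl)hexahydrocyclopenta[d][1,3]dioxin-6-ol (acetonide of 16, cis ring fusion, free OH trans to the ring-fusion oxygen) | CC1(C)[C@H](O)C[C@H]2OC(C)(C)O[C@@](CC=C)(CCC(C)=C)[C@@]12C | intermediate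
18 | (4R,4aS,6S,7aR)-6-bromo-2,2,4a,5,5-pentamethyl-4-(3-methylbut-3-en-1-yl)-4-(prop-2-en-1-yl)hexahydrocyclopenta[d][1,3]dioxine (bromine cis to the ring-fusion oxygen) | CC1(C)[C@@H](Br)C[C@H]2OC(C)(C)O[C@@](CC=C)(CCC(C)=C)[C@@]12C | intermediate
19 | (1R,2S,4S)-4-bromo-2-[(4R)-4-hydroxy-7-methylocta-1,7-dien-4-yl]-2,3,3-trimethylcyclopentan-1-ol | CC1(C)[C@@H](Br)C[C@@H](O)[C@@]1(C)[C@](O)(CC=C)CCC(C)=C | intermediate
20 | (1R)-1-[(1S,3S,5R)-3-bromo-5-hydroxy-1,2,2-trimethylcyclopentyl]-4-methylcyclohex-3-en-1-ol | CC1(C)[C@@H](Br)C[C@@H](O)[C@@]1(C)[C@@]1(O)CCC(C)=CC1 | intermediate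
21 | (1R,2S,4S)-4-bromo-2-[(1R,3S,4S)-3-bromo-4-methyl-7-oxabicyclo[2.2.1]heptan-1-yl]-2,3,3-trimethylcyclopentan-1-ol (ring bromine endo, trans to the oxygen bridge) | CC1(C)[C@@H](Br)C[C@@H](O)[C@@]1(C)[C@]23CC[C@](C)(O2)[C@@H](Br)C3 | intermediate
22 | (1R,3S,4S)-3-bromo-1-[(1S,3S,5R)-3-bromo-5-hydroxy-1,2,2-trimethylcyclopentyl]-4-chloro-4-methylcyclohexan-1-ol | CC1(C)[C@@H](Br)C[C@@H](O)[C@@]1(C)[C@@]1(O)CC[C@](C)(Cl)[C@@H](Br)C1 | target

**Step count and risks**

Total step count: 14. Longest linear sequence: 14 steps (1 to 22); 12 and 15 enter as commercial building blocks.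

Steps most likely to fail:

Step 14 (chlorinolysis of the ether bridge). What may go wrong: ionisation of the other C–O bond (at the carbinol carbon beside the quaternary centre, followed by a 1,2-shift), loss of a proton instead of chloride capture, or chloride attack at the secondary carbon with migration of bromine to the tertiary one. Fallback: the ether is bypassed. The sequence sets out from cyclohexenol 20 (step 13 stopped after the metathesis and 20 isolated) and treats it with NBS and ClTi(Oi-Pr)3 in CH2Cl2 at −20 °C, the reagent pair known for the bromochlorination of allylic alcohols. The tertiary alkoxide, held on tetravalent titanium together with the ring alkoxide, should hand chloride to the methyl-bearing carbon on its own face while the bromonium ion occupies the other face. This comes back to the route at 22 and makes no new compound (none, F0).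

Step 11 (Appel displacement). What may go wrong: substitution at the neopentyl-type carbon is slow, so that E2 loss to the cyclopentene or a 1,2-methyl shift in the oxyphosphonium ion overtakes it. Fallback: bromine is introduced from boron instead of oxygen. The sequence sets out from enone 8; the borylation of step 6 is run without the oxidative work-up and boronate 9 is isolated. NaBH4 with CeCl3·7H2O in MeOH at −78 °C should reduce the ketone from the methyl-bearing face to (1S,3R,5R)-5-hydroxy-N-methoxy-N,1,2,2-tetramethyl-3-(4,4,5,5-tetramethyl-1,3,2-dioxaborolan-2-yl)cyclopentane-1-carboxamide F1. With 3,5-bis(trifluoromethyl)phenyllithium (2.2 equiv, THF, −78 °C; the first equivalent deprotonates the hydroxyl) F1 forms the aryl boronate complex, and NBS then brominates the boron-bearing carbon with inversion to give (1S,3S,5R)-3-bromo-5-hydroxy-N-methoxy-N,1,2,2-tetramethylcyclopentane-1-carboxamide F2. Grignard reagent 13 converts F2 into 1-[(1S,3S,5R)-3-bromo-5-hydroxy-1,2,2-trimethylcyclopentyl]-4-methylpent-4-en-1-one F3. Allylmagnesium bromide 15 under the conditions of step 9 then gives 19, where the fallback comes back to the route; steps 10 to 12 are not needed on this path.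

Step 9 (allyl addition). What may go wrong: facial selectivity opposite to the chelate model (attack past the gem-dimethyl ring carbon), a real possibility because allylmagnesium reagents react very fast. Fallback: the order of the two carbon nucleophiles is reversed, which inverts the carbinol configuration for a given face of attack. The sequence sets out from 11; addition of 15 (THF, −78 °C, cold quench to keep the β,γ-unsaturated ketone from conjugating) gives 1-[(1S,3R,5R)-3,5-dihydroxy-1,2,2-trimethylcyclopentyl]but-3-en-1-one F4, and addition of Grignard reagent 13 to F4 comes back to the route at 16.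

Further compounds

F0 | step 14 | none | none
F1 | step 11 | (1S,3R,5R)-5-hydroxy-N-methoxy-N,1,2,2-tetramethyl-3-(4,4,5,5-tetramethyl-1,3,2-dioxaborolan-2-yl)cyclopentane-1-carboxamide | CC1(C)[C@H](B2OC(C)(C)C(C)(C)O2)C[C@@H](O)[C@@]1(C)C(=O)N(C)OC
F2 | step 11 | (1S,3S,5R)-3-bromo-5-hydroxy-N-methoxy-N,1,2,2-tetramethylcyclopentane-1-carboxamide | CC1(C)[C@@H](Br)C[C@@H](O)[C@@]1(C)C(=O)N(C)OC
F3 | step 11 | 1-[(1S,3S,5R)-3-bromo-5-hydroxy-1,2,2-trimethylcyclopentyl]-4-methylpent-4-en-1-one | CC1(C)[C@@H](Br)C[C@@H](O)[C@@]1(C)C(=O)CCC(C)=C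
F4 | step 9 | 1-[(1S,3R,5R)-3,5-dihydroxy-1,2,2-trimethylcyclopentyl]but-3-en-1-one | CC1(C)[C@H](O)C[C@@H](O)[C@@]1(C)C(=O)CC=C
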